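**Assumption:** the SMILES is read as the (5E)-ylidene (side chain cis to C4–OH), R at the carbon next to the ylidene, S at the diene-side carbon, and a (7E,9Z)-diene. 3-Methyltetronic acid and all named reagents are taken as commercial and achiral.

## Retrosynthetic overview

1. Target ⇒ MOM-protected (5E)-ylidene tetronate; the C5=C bond comes from a kinetically controlled olefination of a new 5-(diphenoxyphosphoryl) tetronate with an α-methyl aldehyde.
2. Aldehyde ⇒ dimethyl acetal; the (E,Z)-diene comes from hydrozirconation/Negishi coupling of a terminal alkyne with a (Z)-vinyl iodide made by carbocupration of propyne.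
3. Alkyne ⇒ β-branched aldehyde; both methyl stereocentres come from metal-free iminium transfer hydrogenations of β-methyl enals. One catalyst antipode serves twice, because the CH2–CHO arm becomes chain at one centre and alkenyl side at the other.
4. The chain grows from 1,1-dimethoxyacetone by two formyl-olefinations and one Wittig/hydrogenation.
5. Rings: furan and tetronic acid are both bought (3-bromofuran, 3-methyltetronic acid); no ring is formed.

## Route

Step 1
Reactants: 1 1,1-dimethoxypropan-2-one; 2 diethyl [(E)-2-(cyclohexylamino)ethenyl]phosphonate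
Product: 4 (2E)-4,4-dimethoxy-3-methylbut-2-enal, via unsaturated N-cyclohexylimine 3 (not isolated)
Conditions: NaH, THF, 0 °C to rt; then aq. AcOH/NaOAc (pH 4.5), rt; (2E)-isomer purified by chromatography
Reagents that add atoms: water, O
Why: Horner–Wadsworth–Emmons formyl-olefination of the activated ketone followed by mild imine hydrolysis gives the β-methyl enal, with the bulkier acetal-bearing group trans to CHO.

Step 2
Reactants: 4 (2E)-4,4-dimethoxy-3-methylbut-2-enal; 5 1-(triphenylphosphoranylidene)propan-2-one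
Product: 7 (3E,6R)-7,7-dimethoxy-6-methylhept-3-en-2-one, via (3R)-4,4-dimethoxy-3-methylbutanal 6 (not isolated)
Conditions: morpholinium salt of (S)-TRIP [(S)-3,3'-bis(2,4,6-triisopropylphenyl)-1,1'-binaphthyl-2,2'-diyl hydrogen phosphate] (20 mol%), Hantzsch ester (1.1 equiv), dioxane, 50 °C; then 5, rt to 40 °C
Reagents that add atoms: none
Why: Key step, counteranion-directed iminium transfer hydrogenation: the chiral phosphate pairs with the (E)-iminium ion and hydride goes to one face of the β-carbon, setting the first stereocentre as R (antipode chosen by analogy with (E)-citral/(R)-TRIP giving (R)-citronellal, with the acetal in the place of the chain); the volatile aldehyde is trapped in the flask by an E-selective Wittig reaction.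

Step 3
Reactants: 7 (3E,6R)-7,7-dimethoxy-6-methylhept-3-en-2-one
Product: 8 (6R)-7,7-dimethoxy-6-methylheptan-2-one
Conditions: H2 (1 atm), Pd/C (5 mol%), EtOAc, rt
Reagents that add atoms: none
Why: Catalytic hydrogenation of the conjugated C=C leaves ketone, acetal and the remote stereocentre untouched.

Step 4
Reactants: 8 (6R)-7,7-dimethoxy-6-methylheptan-2-one; 2 diethyl [(E)-2-(cyclohexylamino)ethenyl]phosphonate
Product: 10 (2E,7R)-8,8-dimethoxy-3,7-dimethyloct-2-enal, via unsaturated N-cyclohexylimine 9 (not isolated)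
Conditions: NaH, THF, 0 °C to rt; then aq. AcOH/NaOAc (pH 4.5), rt; (2E)-isomer separated by chromatography
Reagents that add atoms: water, O
Why: The same Horner–Wadsworth–Emmons formyl-olefination converts the methyl ketone into a citral-type β-methyl enal (E major), as in the classical β-ionone homologation.

Step 5
Reactants: 10 (2E,7R)-8,8-dimethoxy-3,7-dimethyloct-2-enal
Product: 11 (3S,7R)-8,8-dimethoxy-3,7-dimethyloctanal
Conditions: morpholinium salt of (S)-TRIP (20 mol%), Hantzsch ester (1.1 equiv), dioxane, 50 °C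
Reagents that add atoms: none
Why: The same iminium transfer hydrogenation, now on a geranial-like enal (about 90% ee expected), sets the second stereocentre as S; the same catalyst antipode gives the required 1,5-relationship because here the CH2–CHO arm becomes the alkenyl side and not the chain.

Step 6
Reactants: 11 (3S,7R)-8,8-dimethoxy-3,7-dimethyloctanal
Product: 13 (3S,7R)-8,8-dimethoxy-3,7-dimethyloct-1-yne, via enol nonaflate 12 (not isolated)
Conditions: C4F9SO2F (1.3 equiv), P2-Et phosphazene base (2.6 equiv), DMF, −20 °C to rt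
Reagents that add atoms: none
Why: Enol sulfonylation of the aldehyde and E2 elimination of the 1-alkenyl nonaflate give the terminal alkyne without a carbon change; the β-stereocentre is not on the elimination path and the base-stable acetal survives.

Step 7
Reactants: 14 3-bromofuran; 15 oxetane
Product: 17 3-(furan-3-yl)propan-1-ol, via furan-3-yllithium 16 (not isolated)
Conditions: n-BuLi, THF, −78 °C; then 15, BF3·OEt2, −78 °C; aq. NH4Cl
Reagents that add atoms: none
Why: Bromine–lithium exchange at −78 °C (no 3- to 2-lithio migration) and Lewis-acid-promoted oxetane opening install the three-carbon alcohol chain.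

Step 8
Reactants: 17 3-(furan-3-yl)propan-1-ol
Product: 18 3-(3-bromopropyl)furan
Conditions: CBr4, PPh3, CH2Cl2, 0 °C
Reagents that add atoms: carbon tetrabromide, BrC(Br)(Br)Br
Why: The Appel reaction converts the primary alcohol into the bromide under neutral conditions that the furan tolerates.

Step 9
Reactants: 18 3-(3-bromopropyl)furan; 19 propyne
Product: 23 3-[(4Z)-5-iodo-4-methylpent-4-en-1-yl]furan, via Grignard reagent 20 (not isolated), via alkylcopper 21 (not isolated), via (Z)-alkenylcopper 22 (not isolated)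
Conditions: Mg, Et2O, reflux; CuBr·SMe2 (1 equiv), Et2O/Me2S, −45 °C; propyne, −25 °C; I2, −50 to 0 °C
Reagents that add atoms: iodine, II
Why: Normant carbocupration adds the alkyl group and copper syn across propyne (alkyl to the internal carbon), and iodinolysis with retention gives the (Z)-trisubstituted vinyl iodide with iodine cis to the furylpropyl chain.

Step 10
Reactants: 13 (3S,7R)-8,8-dimethoxy-3,7-dimethyloct-1-yne; 23 3-[(4Z)-5-iodo-4-methylpent-4-en-1-yl]furan
Product: 26 3-[(4Z,6E,8S,12R)-13,13-dimethoxy-4,8,12-trimethyltrideca-4,6-dien-1-yl]furan, via alkenylzirconocene chloride 24 (not isolated), via alkenylzinc chloride 25 (not isolated)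
Conditions: Cp2Zr(H)Cl, THF, rt; ZnCl2, THF, 0 °C; 23, Pd(PPh3)4 (5 mol%), rt
Reagents that add atoms: none
Why: Syn-hydrozirconation puts zirconium on the terminal carbon (E), and Zr-to-Zn transmetalation with Negishi coupling joins the two alkenyl partners with retention at both, giving the (E,Z)-diene.

Step 11
Reactants: 26 3-[(4Z,6E,8S,12R)-13,13-dimethoxy-4,8,12-trimethyltrideca-4,6-dien-1-yl]furan
Product: 27 (2R,6S,7E,9Z)-13-(furan-3-yl)-2,6,10-trimethyltrideca-7,9-dienal
Conditions: LiBF4, MeCN/H2O (98:2), rt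
Reagents that add atoms: water, O
Why: Near-neutral acetal hydrolysis frees the α-methyl aldehyde without epimerisation and without harm to the furan or diene; the aldehyde is used at once.

Step 12
Reactants: 28 4-hydroxy-3-methylfuran-2(5H)-one (3-methyltetronic acid)
Product: 29 4-(methoxymethoxy)-3-methylfuran-2(5H)-one
Conditions: MOMCl, i-Pr2NEt, CH2Cl2, 0 °C to rt
Reagents that add atoms: chloromethyl methyl ether, COCCl
Why: O-Alkylation of the vinylogous acid with a hard electrophile gives the 4-O-MOM tetronate, which masks the acidic OH for the following carbanion chemistry.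

Step 13
Reactants: 29 4-(methoxymethoxy)-3-methylfuran-2(5H)-one
Product: 31 diphenyl [3-(methoxymethoxy)-4-methyl-5-oxo-2,5-dihydrofuran-2-yl]phosphonate (racemic), via phosphonite 30 (not isolated)
Conditions: LiN(i-Pr)2 (2.1 equiv), THF, −78 °C; ClP(OPh)2, −78 to 0 °C; AcOH; then t-BuOOH, 0 °C
Reagents that add atoms: diphenyl phosphorochloridite, ClP(Oc1ccccc1)Oc1ccccc1; tert-butyl hydroperoxide, CC(C)(C)OO
Why: The C5 lithium dienolate of the tetronate is trapped on carbon by the soft trivalent phosphorus chloride and the phosphonite is oxidised to the phosphonate (C-phosphonylation of lactone enolates via phosphorochloridites).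

Step 14
Reactants: 27 (2R,6S,7E,9Z)-13-(furan-3-yl)-2,6,10-trimethyltrideca-7,9-dienal; 31 diphenyl [3-(methoxymethoxy)-4-methyl-5-oxo-2,5-dihydrofuran-2-yl]phosphonate
Product: 32 (5E)-5-[(2R,6S,7E,9Z)-13-(furan-3-yl)-2,6,10-trimethyltrideca-7,9-dien-1-ylidene]-4-(methoxymethoxy)-3-methylfuran-2(5H)-one
Conditions: KN(SiMe3)2 (0.98 equiv), 18-crown-6, THF, −78 °C; then 27, −78 to −40 °C
Reagents that add atoms: none
Why: Proposed new method: an Ando-type diaryl phosphonate olefination moved to the vinylogous 5-position of a tetronate; the electron-poor diphenoxyphosphoryl group should make addition of the potassium furanolate to the aldehyde irreversible and elimination fast, so the kinetic adduct (open anti-periplanar transition state, aldehyde chain beside ring O1 and away from the C4–OMOM flank) collapses by syn-elimination to the alkene with the chain cis to C4, the (5E)-ylidene that thermodynamic dehydrations do not give; closest known reactions are Still–Gennari/Ando Z-selective Horner–Wadsworth–Emmons olefinations of α-substituted phosphonoacetates and Wittig olefinations of 5-phosphonio tetronates.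

Step 15
Reactants: 32 (5E)-5-[(2R,6S,7E,9Z)-13-(furan-3-yl)-2,6,10-trimethyltrideca-7,9-dien-1-ylidene]-4-(methoxymethoxy)-3-methylfuran-2(5H)-one
Product: 33 (5E)-5-[(2R,6S,7E,9Z)-13-(furan-3-yl)-2,6,10-trimethyltrideca-7,9-dien-1-ylidene]-4-hydroxy-3-methylfuran-2(5H)-one
Conditions: 1 M aq. HCl, THF, 0 °C to rt, short contact, light excluded
Reagents that add atoms: none
Why: The MOM group on a vinylogous acid is a very labile mixed acetal and hydrolyses under mild acid that leaves the 3-alkylfuran, the diene and the (5E)-ylidene intact, giving the target.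

## Compound list

1 | 1,1-dimethoxypropan-2-one | COC(OC)C(C)=O | starting material
2 | diethyl [(E)-2-(cyclohexylamino)ethenyl]phosphonate | CCOP(=O)(/C=C/NC1CCCCC1)OCC | starting material
3 | (2E)-N-cyclohexyl-4,4-dimethoxy-3-methylbut-2-en-1-imine | COC(OC)/C(C)=C/C=NC1CCCCC1 | intermediate
4 | (2E)-4,4-dimethoxy-3-methylbut-2-enal | COC(OC)/C(C)=C/C=O | intermediate
5 | 1-(triphenylphosphoranylidene)propan-2-one | CC(=O)C=P(c1ccccc1)(c1ccccc1)c1ccccc1 | starting material
6 | (3R)-4,4-dimethoxy-3-methylbutanal | COC(OC)[C@H](C)CC=O | intermediate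
7 | (3E,6R)-7,7-dimethoxy-6-methylhept-3-en-2-one | COC(OC)[C@H](C)C/C=C/C(C)=O | intermediate
8 | (6R)-7,7-dimethoxy-6-methylheptan-2-one | COC(OC)[C@H](C)CCCC(C)=O | intermediate
9 | (2E,7R)-N-cyclohexyl-8,8-dimethoxy-3,7-dimethyloct-2-en-1-imine | COC(OC)[C@H](C)CCC/C(C)=C/C=NC1CCCCC1 | intermediate
10 | (2E,7R)-8,8-dimethoxy-3,7-dimethyloct-2-enal | COC(OC)[C@H](C)CCC/C(C)=C/C=O | intermediate
11 | (3S,7R)-8,8-dimethoxy-3,7-dimethyloctanal | COC(OC)[C@H](C)CCC[C@H](C)CC=O | intermediate
12 | (3S,7R)-8,8-dimethoxy-3,7-dimethyloct-1-en-1-yl nonafluorobutane-1-sulfonate (E/Z mixture) | COC(OC)[C@H](C)CCC[C@H](C)C=COS(=O)(=O)C(F)(F)C(F)(F)C(F)(F)C(F)(F)F | intermediate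
13 | (3S,7R)-8,8-dimethoxy-3,7-dimethyloct-1-yne | COC(OC)[C@H](C)CCC[C@H](C)C#C | intermediate
14 | 3-bromofuran | Brc1ccoc1 | starting material
15 | oxetane | C1COC1 | starting material
16 | furan-3-yllithium | [Li]c1ccoc1 | intermediate
17 | 3-(furan-3-yl)propan-1-ol | OCCCc1ccoc1 | intermediate
18 | 3-(3-bromopropyl)furan | BrCCCc1ccoc1 | intermediate
19 | propyne | CC#C | starting material
20 | bromo[3-(furan-3-yl)propyl]magnesium | Br[Mg]CCCc1ccoc1 | intermediate
21 | [3-(furan-3-yl)propyl]copper | [Cu]CCCc1ccoc1 | intermediate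
22 | [(1Z)-5-(furan-3-yl)-2-methylpent-1-en-1-yl]copper | [Cu]/C=C(/C)CCCc1ccoc1 | intermediate
23 | 3-[(4Z)-5-iodo-4-methylpent-4-en-1-yl]furan | I/C=C(/C)CCCc1ccoc1 | intermediate
24 | chlorobis(cyclopentadienyl)[(1E,3S,7R)-8,8-dimethoxy-3,7-dimethyloct-1-en-1-yl]zirconium | COC(OC)[C@H](C)CCC[C@H](C)/C=C/[Zr](Cl)(C1C=CC=C1)C1C=CC=C1 | intermediate
25 | chloro[(1E,3S,7R)-8,8-dimethoxy-3,7-dimethyloct-1-en-1-yl]zinc | COC(OC)[C@H](C)CCC[C@H](C)/C=C/[Zn]Cl | intermediate
26 | 3-[(4Z,6E,8S,12R)-13,13-dimethoxy-4,8,12-trimethyltrideca-4,6-dien-1-yl]furan | COC(OC)[C@H](C)CCC[C@H](C)/C=C/C=C(/C)CCCc1ccoc1 | intermediate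
27 | (2R,6S,7E,9Z)-13-(furan-3-yl)-2,6,10-trimethyltrideca-7,9-dienal | O=C[C@H](C)CCC[C@H](C)/C=C/C=C(/C)CCCc1ccoc1 | intermediate
28 | 4-hydroxy-3-methylfuran-2(5H)-one | CC1=C(O)COC1=O | starting material
29 | 4-(methoxymethoxy)-3-methylfuran-2(5H)-one | CC1=C(OCOC)COC1=O | intermediate
30 | diphenyl [3-(methoxymethoxy)-4-methyl-5-oxo-2,5-dihydrofuran-2-yl]phosphonite (racemic) | CC1=C(OCOC)C(P(Oc2ccccc2)Oc2ccccc2)OC1=O | intermediate
31 | diphenyl [3-(methoxymethoxy)-4-methyl-5-oxo-2,5-dihydrofuran-2-yl]phosphonate (racemic) | CC1=C(OCOC)C(P(=O)(Oc2ccccc2)Oc2ccccc2)OC1=O | intermediate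
32 | (5E)-5-[(2R,6S,7E,9Z)-13-(furan-3-yl)-2,6,10-trimethyltrideca-7,9-dien-1-ylidene]-4-(methoxymethoxy)-3-methylfuran-2(5H)-one | CC1=C(OCOC)/C(=C\[C@H](C)CCC[C@H](C)/C=C/C=C(/C)CCCc2ccoc2)OC1=O | intermediate
33 | (5E)-5-[(2R,6S,7E,9Z)-13-(furan-3-yl)-2,6,10-trimethyltrideca-7,9-dien-1-ylidene]-4-hydroxy-3-methylfuran-2(5H)-one | CC1=C(O)/C(=C\[C@H](C)CCC[C@H](C)/C=C/C=C(/C)CCCc2ccoc2)OC1=O | target

## Step count and risks

Total step count: 15. Longest linear sequence: 10 (steps 1, 2, 3, 4, 5, 6, 10, 11, 14, 15).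

Two transfer hydrogenations at about 90% ee each would give the target with roughly 10% of 1,5-diastereomers; these would have to be removed by preparative HPLC at the end.

**Step 14 (the proposed new olefination).** The stabilised furanolate may add reversibly and drift to the thermodynamic (5Z)-isomer, or add too slowly. The fallback sets out from 27 and 29 and returns at 32. Lithiation of 29 (LiN(i-Pr)2, THF, −78 °C) and addition of 27 give the aldol adducts 5-[(2R,6S,7E,9Z)-13-(furan-3-yl)-1-hydroxy-2,6,10-trimethyltrideca-7,9-dien-1-yl]-4-(methoxymethoxy)-3-methylfuran-2(5H)-one F1. MsCl/Et3N converts them into (2R,6S,7E,9Z)-13-(furan-3-yl)-1-[3-(methoxymethoxy)-4-methyl-5-oxo-2,5-dihydrofuran-2-yl]-2,6,10-trimethyltrideca-7,9-dien-1-yl methanesulfonate F2. DBU eliminates to a mixture of 32 and (5Z)-5-[(2R,6S,7E,9Z)-13-(furan-3-yl)-2,6,10-trimethyltrideca-7,9-dien-1-ylidene]-4-(methoxymethoxy)-3-methylfuran-2(5H)-one F3. The Z-isomer is expected to predominate; 32 is isolated by chromatography and the Z-isomer is photo-equilibrated (350 nm) and recycled. This is the classical aldol–dehydration route to ylidene tetronates and is lower-yielding for the E-isomer.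

**Step 6 (one-step aldehyde-to-alkyne conversion).** The (E)-enol nonaflate may eliminate slowly and the strong base may cause side reactions. The fallback sets out from 11 and returns at 13. Me3SiCl/Et3N/NaI in MeCN gives the silyl enol ether {[(3S,7R)-8,8-dimethoxy-3,7-dimethyloct-1-en-1-yl]oxy}trimethylsilane F4. Ozonolysis (O3, CH2Cl2, −78 °C; PPh3) gives the one-carbon-shorter aldehyde (2S,6R)-7,7-dimethoxy-2,6-dimethylheptanal F5. Ohira–Bestmann homologation (dimethyl (1-diazo-2-oxopropyl)phosphonate, K2CO3, MeOH, 0 °C) restores the carbon and gives 13.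

**Step 5 (transfer hydrogenation of the unhindered aliphatic enal).** The enantioselectivity may fall below 90%, and E/Z erosion of the enal would lower it further. The fallback sets out from 10 and returns at 11. Luche reduction (NaBH4, CeCl3·7H2O, MeOH) gives (2E,7R)-8,8-dimethoxy-3,7-dimethyloct-2-en-1-ol F6. Hydroxyl-directed hydrogenation with Ru(OAc)2[(R)-BINAP] (H2, MeOH; the geraniol to (S)-citronellol precedent) gives (3S,7R)-8,8-dimethoxy-3,7-dimethyloctan-1-ol F7. Dess–Martin oxidation gives 11.

## Further compounds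

F1 | step 14 | 5-[(2R,6S,7E,9Z)-13-(furan-3-yl)-1-hydroxy-2,6,10-trimethyltrideca-7,9-dien-1-yl]-4-(methoxymethoxy)-3-methylfuran-2(5H)-one (diastereomer mixture at ring C5 and the carbinol carbon) | CC1=C(OCOC)C(OC1=O)C(O)[C@H](C)CCC[C@H](C)/C=C/C=C(/C)CCCc1ccoc1
F2 | step 14 | (2R,6S,7E,9Z)-13-(furan-3-yl)-1-[3-(methoxymethoxy)-4-methyl-5-oxo-2,5-dihydrofuran-2-yl]-2,6,10-trimethyltrideca-7,9-dien-1-yl methanesulfonate (diastereomer mixture) | CC1=C(OCOC)C(OC1=O)C(OS(C)(=O)=O)[C@H](C)CCC[C@H](C)/C=C/C=C(/C)CCCc1ccoc1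
F3 | step 14 | (5Z)-5-[(2R,6S,7E,9Z)-13-(furan-3-yl)-2,6,10-trimethyltrideca-7,9-dien-1-ylidene]-4-(methoxymethoxy)-3-methylfuran-2(5H)-one | CC1=C(OCOC)/C(=C/[C@H](C)CCC[C@H](C)/C=C/C=C(/C)CCCc2ccoc2)OC1=O
F4 | step 6 | {[(3S,7R)-8,8-dimethoxy-3,7-dimethyloct-1-en-1-yl]oxy}trimethylsilane (E/Z mixture) | COC(OC)[C@H](C)CCC[C@H](C)C=CO[Si](C)(C)C
F5 | step 6 | (2S,6R)-7,7-dimethoxy-2,6-dimethylheptanal | COC(OC)[C@H](C)CCC[C@H](C)C=O
F6 | step 5 | (2E,7R)-8,8-dimethoxy-3,7-dimethyloct-2-en-1-ol | COC(OC)[C@H](C)CCC/C(C)=C/CO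
F7 | step 5 | (3S,7R)-8,8-dimethoxy-3,7-dimethyloctan-1-ol | COC(OC)[C@H](C)CCC[C@H](C)CCO
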